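## The problem

Compound 27 is a 1,7-dioxadispiro[4.0.4.2]dodeca-3,9-diene-2,8-dione. It is a cyclobutane whose neighbouring carbons C5 and C6 are each the spiro carbon of a 4-bromo-2(5H)-furanone, while C11 and C12 carry a trans pair of bromines. The core is C2-symmetric, (5S,6S,11R,12R). The two lactone oxygens are trans, and each is trans to the bromine on the adjacent ring carbon, so every ring bromine sits syn to a bromovinyl carbon (C4 or C10). This crowded pattern is what two anti additions of oxygen and bromine across cyclobutene double bonds deliver; equilibrating chemistry would not be expected to give it. The two double bonds needed for these additions cannot exist together (they would make a cyclobutadiene), so the additions must be consecutive, and the centres set first (C5, C12) must steer the second pair (C6, C11). The 1-acetoxybutyl groups at C3 and C9 are (S) and (R). Their carbinol carbons are insulated from the core by an sp2 carbon, so they need reagent control, and the unlike pattern on a C2 core requires that the two ends be told apart once. The functional groups are fragile. C4–Br and C10–Br are vinylogous acyl bromides, open to addition–elimination by amines, alkoxides, phosphines and hydride and to insertion of zerovalent palladium. The ring bromides lie β to any carbanion made on the ring. The acetates are allylic, of Morita–Baylis–Hillman type. The enabling feature is that in the bis-butyl skeleton 22 the CH2 groups bonded to C3 and C9 are the only allylic C–H bonds (C5 and C6 are quaternary, C11–H and C12–H are homoallylic). Both chain oxygens can therefore be introduced last, and the core can be built with achiral butyl chains.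

## Retrosynthesis

27 to 26. The C–O bond of the (R)-acetate is cut with inversion, which leads to the (S)-alcohol 26 and acetic acid (Mitsunobu). The unlike diol cannot be made by a single reduction, because the two ketones of a C2-symmetric diketone are homotopic and one chiral catalyst gives the like diol. Inverting one of two identical ends is the shortest correction. The forward step must be a clean SN2 at an allylic carbinol.

26 to 25 to 24. Removing the acetyl group gives the (S,S)-diol 25. Its two hydroxyls are exchanged by the C2 axis, so mono-acetylation gives one compound. Replacing the two carbinol C–H bonds by C=O gives diketone 24, which has no chain stereocentres. The forward reduction must be catalyst-controlled and 1,2-selective.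

24 to 22. This is the key cut: both ketone oxygens are removed, which leaves the bis-butyl compound 22. The alternative of carrying oxygenated chains through the core synthesis puts epimerisable or eliminable centres next to every enolate and organometallic used there. Compound 22 has only the four rigid core stereocentres. The forward reaction must oxidise two allylic CH2 groups in the presence of four bromides and two strained lactones.

22 to 21 to 20. The O7–C6 and C11–Br bonds are cut together. The precursor is dienoic acid 21 (from tert-butyl ester 20), a cyclobutene that bears the (E)-3-bromo-2-butylacrylic acid arm on C1 and an allylic bromide on C3. Anti addition guarantees the trans O/Br relation. The existing C3 bromide should direct Br+ to the opposite face, and the first lactone keeps the two bromovinyl groups apart. The CHBr carbon changes descriptor from S (C3 in 16 to 21) to R (C12 in 22 to 27) through CIP priorities only.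

20 to 19 to 17 and 7. The C1=C2 double bond is traced to tertiary alcohol 19 (dehydration), and the C1–C(vinyl) bond to cyclobutanone 17 and the magnesium carbenoid 18 made from dibromoacrylate 7. A cross-coupling at this point is rejected for three reasons. Enolising 17 would expel the β-bromide. Zerovalent palladium would insert into the vinyl bromide. It would also ionise the allylic bromide and the allylic lactone of the product. Carbonyl addition followed by syn-elimination needs neither base nor transition metal. The tert-butyl ester is required so that the tertiary alkoxide cannot lactonise.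

17 to 16 to 15. The ketone is masked as its dimethyl ketal 16. Cutting O5–C4 and C3–Br of 16 gives the achiral dienoic acid 15, so the first bromolactonisation can be controlled by a chiral catalyst alone. A silyl-protected carbinol in place of the ketal would make 15 chiral and racemic and would set the catalyst against the substrate.

15 to 14 to 11 and 3. The ring–arm C(sp2)–C(sp2) bond is cut. Triflate 11 is the electrophile and zinc reagent 13 the nucleophile, made from dibromoacrylate 3 through carbenoid 12. The exchange takes place cis to the ester, which fixes the ring cis to the carboxyl, the geometry that lactonisation needs. A direct Suzuki coupling of the dibromide would leave this geometry to chance.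

Small fragments. Triflate 11 comes from ketal ketone 10, which comes from cyclobutane-1,2-dione 9, which comes from the commercial acyloin bis-silyl ether 8. Dibromoacrylate 3 comes from keto ester 1 and carbon tetrabromide 2. Dibromoacrylate 7 comes from keto ester 6, which is made from oxalate 4 and Grignard reagent 5.

## Roads not taken

Alternative 1: The cut is at C3–C4 and C9–C10 of both lactones. LiN(SiMe3)2 would enolise two acyloxy ester units, and each enolate would attack the ester carbon on its own ring carbon (two-directional Dieckmann). This gives the bis(tetronic acid) A1 with the (S) and (R) chains already present as silyl ethers; the enols would then be exchanged for bromine and the silyl groups for acetyl. Merits: the chain stereocentres come from bought or easily made chiral acids, no late oxidation, reduction or inversion is needed, and enol-to-vinyl-bromide exchange is reliable. Weak points: the key step does nothing for the real difficulty, a cyclobutane with two tertiary carbinols and two bromides in the crowded relative configuration, which must exist beforehand. The β-silyloxy ester enolates can lose silanolate. The amide base meets secondary bromides. The (S) and (R) acyl groups must still be placed on two homotopic hydroxyls. After the core, this road is shorter than the chosen one and avoids its three chain-adjusting steps. Against that, the chosen plan builds the core stereochemistry through two anti additions and keeps the chains inert until the end.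

Alternative 2: The cut is at C2–C3 and C8–C9. Pd(PPh3)4 under CO in methanol would ionise two propargylic carbonate units anti and carbonylate the allenylpalladium species to the bis(allenoate) A2, with each ester on the face away from the neighbouring ring bromine. Bromolactonisation of the two allenoic acid units would then form the C–Br and C–O bonds of both butenolides with the chains in place. Merits: bromolactonisation of 2,3-allenoic acids to 4-bromobutenolides is among the most dependable routes to this ring, axis-to-centre transfer would set the spiro carbons, and the endgame is the shortest of all. Weak points: two allene axes must be correct on a substrate that carries bromides next to the ionising centres. Allenoates epimerise with nucleophiles. The acetoxy group β to the new ester can be eliminated. Two chains of opposite configuration must be attached to a C2 core, so the ends must be differentiated early on sensitive material. If the axes can be controlled, this road is better in step count. The chosen plan instead derives the ring stereochemistry from the anti course of bromolactonisation and sets the chain configuration late, on one compound at a time.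

Alternative 3: The cut is at C4–Br, C3–C(carbinol) and O1–C2 on both sides. MgBr2 would add bromide to the β-carbon of two ynoate arms, the bromoallenolates would add to butanal A5, and the tertiary alkoxides would close both lactones by displacing the ester alkoxide, which gives the unlike diol A3. Merits: one operation makes six bonds and both rings; this is the most step-economic road, and no redox adjustment follows. Weak points: nothing controls the two new carbinol centres, so A3 is formed together with the like diols 25 and A4 and must be separated from them. The tertiary propargylic alcohols with the crowded O/Br relation are still required. The geometry of the aldol step decides whether lactonisation can occur. In length this road is clearly better than the chosen one. The chosen plan offers a single compound at every stage and reagent control of both carbinol centres, and its diketone 24 would also be the outlet for recycling unwanted diol isomers of this alternative.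

Key step: step 14

Remark: the sense of induction of the cinchona catalyst in step 9 cannot be predicted with certainty for this substrate; it is assumed that the hydroquinidine-derived catalyst gives (3S,4S)-16, and its hydroquinine pseudoenantiomer would be used otherwise.

Step 1
Reactants: 1 methyl 2-oxohexanoate; 2 carbon tetrabromide
Product: 3 methyl 2-butyl-3,3-dibromoprop-2-enoate
Conditions: PPh3 (2 equiv), CH2Cl2, 0 °C to rt
Reagents that add atoms: none
Why: Ramirez dibromo-olefination; the ylide Ph3P=CBr2 reacts readily with the activated keto group of an α-keto ester, and no stereochemistry arises.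

Step 2
Reactants: 4 di-tert-butyl oxalate; 5 butylmagnesium chloride
Product: 6 tert-butyl 2-oxohexanoate
Conditions: THF, −78 °C; aqueous quench
Reagents that add atoms: none
Why: Mono-addition of a Grignard reagent to a dialkyl oxalate; the tetrahedral magnesium alkoxide survives at −78 °C, so the second addition is avoided. The tert-butyl ester is needed in step 11.

Step 3
Reactants: 6 tert-butyl 2-oxohexanoate; 2 carbon tetrabromide
Product: 7 tert-butyl 2-butyl-3,3-dibromoprop-2-enoate
Conditions: PPh3 (2 equiv), CH2Cl2, 0 °C to rt
Reagents that add atoms: none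
Why: Ramirez dibromo-olefination as in step 1.

Step 4
Reactants: 8 1,2-bis(trimethylsilyloxy)cyclobutene
Product: 9 cyclobutane-1,2-dione
Conditions: Br2 (1 equiv), pentane, −60 °C to rt, exclusion of moisture
Reagents that add atoms: none
Why: Oxidative desilylation of the ene-diol bis-silyl ether by bromine, the standard preparation of this dione; anhydrous, base-free conditions avoid benzilic-type ring contraction.

Step 5
Reactants: 9 cyclobutane-1,2-dione
Product: 10 2,2-dimethoxycyclobutan-1-one
Conditions: HC(OMe)3, MeOH, p-toluenesulfonic acid monohydrate (cat.), rt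
Reagents that add atoms: trimethyl orthoformate, COC(OC)OC; methanol, CO
Why: Acid-catalysed mono-ketalisation of a 1,2-dione; the second carbonyl is deactivated and shielded by the new ketal. The ketal makes this carbon achiral and non-enolisable and keeps the later cyclobutene from being an enone.

Step 6
Reactants: 10 2,2-dimethoxycyclobutan-1-one
Product: 11 4,4-dimethoxycyclobut-1-en-1-yl trifluoromethanesulfonate
Conditions: KN(SiMe3)2, THF, −78 °C; PhN(SO2CF3)2, −78 °C to 0 °C
Reagents that add atoms: N-phenylbis(trifluoromethanesulfonimide), O=S(=O)(N(c1ccccc1)S(=O)(=O)C(F)(F)F)C(F)(F)F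
Why: Enol triflate formation; enolisation is possible only towards the CH2 carbon, so the position of the future ring double bond is unambiguous.

Step 7
Reactants: 3 methyl 2-butyl-3,3-dibromoprop-2-enoate; 11 4,4-dimethoxycyclobut-1-en-1-yl trifluoromethanesulfonate
Product: 14 methyl (2E)-3-bromo-2-butyl-3-(4,4-dimethoxycyclobut-1-en-1-yl)prop-2-enoate, via magnesium carbenoid 12 (not isolated), via alkenylzinc chloride 13 (not isolated)
Conditions: 3, iPrMgCl·LiCl, THF, −78 °C; ZnCl2, −78 °C; then 11, Pd(PPh3)4 (5 mol %), −78 °C to rt
Reagents that add atoms: none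
Why: Bromine–magnesium exchange on a 2-substituted 3,3-dibromoacrylate takes place at the bromine cis to the ester (five-membered chelate), and the chelate stabilises the carbenoid at −78 °C. Transmetalation to zinc and Negishi coupling with retention place the ring cis to the ester, the geometry needed for lactonisation. The triflate undergoes oxidative addition to zerovalent palladium faster than the hindered tetrasubstituted vinyl bromide of the product.

Step 8
Reactants: 14 methyl (2E)-3-bromo-2-butyl-3-(4,4-dimethoxycyclobut-1-en-1-yl)prop-2-enoate
Product: 15 (2E)-3-bromo-2-butyl-3-(4,4-dimethoxycyclobut-1-en-1-yl)prop-2-enoic acid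
Conditions: LiOH·H2O, THF/MeOH/H2O, 0 °C to rt; cold 0.5 M HCl to pH 4
Reagents that add atoms: lithium hydroxide, [Li+].[OH-]
Why: Saponification; the ketal is stable to base, and the hindered tetrasubstituted β-bromo enoate resists addition–elimination under these mild conditions.

Step 9
Reactants: 15 (2E)-3-bromo-2-butyl-3-(4,4-dimethoxycyclobut-1-en-1-yl)prop-2-enoic acid
Product: 16 (3S,4S)-3,8-dibromo-7-butyl-1,1-dimethoxy-5-oxaspiro[3.4]oct-7-en-6-one
Conditions: N-bromosuccinimide, hydroquinidine 1,4-phthalazinediyl diether (10 mol %), benzoic acid, CHCl3/hexane, −40 °C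
Reagents that add atoms: N-bromosuccinimide, O=C1CCC(=O)N1Br
Why: Catalytic asymmetric 5-exo bromolactonisation of an alkenoic acid; the catalyst-bound carboxylate closes on the ring carbon that bears the arm while Br+ is delivered to the CH carbon from the opposite face. Anti addition makes O5 and the C3 bromine trans, and the catalyst alone distinguishes the enantiotopic faces of achiral 15.

Step 10
Reactants: 16 (3S,4S)-3,8-dibromo-7-butyl-1,1-dimethoxy-5-oxaspiro[3.4]oct-7-en-6-one
Product: 17 (3S,4S)-3,8-dibromo-7-butyl-5-oxaspiro[3.4]oct-7-ene-1,6-dione
Conditions: CF3CO2H/H2O (9:1), CH2Cl2, 0 °C to rt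
Reagents that add atoms: water, O
Why: Acid hydrolysis of the dimethyl ketal; lactone and bromides tolerate acid, and no base is present that could eliminate HBr from the β-bromo ketone.

Step 11
Reactants: 7 tert-butyl 2-butyl-3,3-dibromoprop-2-enoate; 17 (3S,4S)-3,8-dibromo-7-butyl-5-oxaspiro[3.4]oct-7-ene-1,6-dione
Product: 19 tert-butyl (2E)-3-bromo-2-butyl-3-[(3S,4S)-3,8-dibromo-7-butyl-1-hydroxy-6-oxo-5-oxaspiro[3.4]oct-7-en-1-yl]prop-2-enoate (both C1 epimers), via magnesium carbenoid 18 (not isolated)
Conditions: 7, iPrMgCl·LiCl, THF, −78 °C; then 17, LaCl3·2LiCl, THF, −78 °C; water quench at −78 °C; crude product filtered through neutral alumina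
Reagents that add atoms: none
Why: 1,2-Addition of the chelated alkenylmagnesium carbenoid to the strained cyclobutanone, the most electrophilic carbonyl present; the lanthanum salt favours addition over enolisation, which would expel the β-bromide. The tert-butyl ester keeps the tertiary alkoxide from lactonising, and the new C1 centre is destroyed in step 12.

Step 12
Reactants: 19 tert-butyl (2E)-3-bromo-2-butyl-3-[(3S,4S)-3,8-dibromo-7-butyl-1-hydroxy-6-oxo-5-oxaspiro[3.4]oct-7-en-1-yl]prop-2-enoate
Product: 20 tert-butyl (2E)-3-bromo-2-butyl-3-[(3S,4S)-3,8-dibromo-7-butyl-6-oxo-5-oxaspiro[3.4]octa-1,7-dien-1-yl]prop-2-enoate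
Conditions: methyl N-(triethylammoniosulfonyl)carbamate (Burgess reagent), toluene, 50 °C
Reagents that add atoms: none
Why: Burgess dehydration by syn-elimination of the sulfamate; only C2 carries β-hydrogens (C4 is quaternary), and each C1 epimer has one syn to the leaving group. No carbanion is formed at C2, so the C3 bromide survives and the second cyclobutene appears as an allylic bromide.

Step 13
Reactants: 20 tert-butyl (2E)-3-bromo-2-butyl-3-[(3S,4S)-3,8-dibromo-7-butyl-6-oxo-5-oxaspiro[3.4]octa-1,7-dien-1-yl]prop-2-enoate
Product: 22 (5S,6S,11R,12R)-4,10,11,12-tetrabromo-3,9-dibutyl-1,7-dioxadispiro[4.0.4.2]dodeca-3,9-diene-2,8-dione, via dienoic acid 21 (not isolated)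
Conditions: CF3CO2H, CH2Cl2, 0 °C; evaporation; N-bromosuccinimide, MeCN, −20 °C to 0 °C, no base
Reagents that add atoms: N-bromosuccinimide, O=C1CCC(=O)N1Br
Why: Acidolysis of the tert-butyl ester, then substrate-controlled 5-exo bromolactonisation. Br+ should add to C2 anti to the C3 bromine, and the acid closes on C1 from the other face, which also keeps the two bromovinyl groups on opposite sides; anti addition makes the new C–O and C–Br bonds trans. Base is omitted so that carboxylate SN2′ displacement of the allylic bromide cannot compete.

Step 14
Reactants: 22 (5S,6S,11R,12R)-4,10,11,12-tetrabromo-3,9-dibutyl-1,7-dioxadispiro[4.0.4.2]dodeca-3,9-diene-2,8-dione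
Product: 24 (5S,6S,11R,12R)-4,10,11,12-tetrabromo-3,9-dibutanoyl-1,7-dioxadispiro[4.0.4.2]dodeca-3,9-diene-2,8-dione, via bis(tert-butylperoxide) 23 (not isolated)
Conditions: Rh2(C6H10NO)4 (dirhodium tetrakis(caprolactamate), 1 mol % in two portions), tert-butyl hydroperoxide (70% in water, 10 equiv), 1,2-dichloroethane, 40 °C, no base
Reagents that add atoms: tert-butyl hydroperoxide, CC(C)(C)OO
Why: Rh2(C6H10NO)4 is oxidised by the hydroperoxide by one electron to the mixed-valent Rh2(5+) state and in this cycle releases tert-butylperoxyl radicals, which abstract a hydrogen atom from the chain CH2 on C3 and, independently, on C9. Each allyl radical is captured by a second peroxyl radical at the chain carbon to give the mixed peroxide 23, because capture at C4 or C10 would break conjugation with the lactone carbonyl and would have to occur at a carbon that bears bromine and adjoins the quaternary spiro centre. The peroxide then loses tert-butanol (Kornblum–DeLaMare-type collapse) to give the conjugated ketone. The closest known reaction is the dirhodium caprolactamate/tert-butyl hydroperoxide oxidation of cycloalkenes to enones and of enones to ene-diones. No ring closes and no stereocentre is formed, since both new carbons are sp2, and the four core stereocentres carry no activated hydrogen. The step needs site selectivity, which the substrate secures because these two CH2 groups are its only allylic C–H bonds. It also needs chemoselectivity towards the vinylogous acyl bromides, which is secured by leaving out the usual carbonate base so that no hydroperoxide anion can displace bromide by addition–elimination. The two chains are related by the C2 axis and react alike, so the mono-ketone is only transient.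

Step 15
Reactants: 24 (5S,6S,11R,12R)-4,10,11,12-tetrabromo-3,9-dibutanoyl-1,7-dioxadispiro[4.0.4.2]dodeca-3,9-diene-2,8-dione
Product: 25 (5S,6S,11R,12R)-4,10,11,12-tetrabromo-3,9-bis[(1S)-1-hydroxybutyl]-1,7-dioxadispiro[4.0.4.2]dodeca-3,9-diene-2,8-dione
Conditions: (R)-1-methyl-3,3-diphenyltetrahydro-1H,3H-pyrrolo[1,2-c][1,3,2]oxazaborole ((R)-Me-CBS, 0.4 equiv), catecholborane (3 equiv), toluene/CH2Cl2, −78 °C; MeOH quench
Reagents that add atoms: none
Why: Corey–Bakshi–Shibata reduction; the butenolide carbon acts as the large and propyl as the small substituent, so the (R)-catalyst should give the (S)-carbinol at each of the two homotopic ketones. Low temperature and the catalysed pathway favour 1,2- over 1,4-hydride delivery.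

Step 16
Reactants: 25 (5S,6S,11R,12R)-4,10,11,12-tetrabromo-3,9-bis[(1S)-1-hydroxybutyl]-1,7-dioxadispiro[4.0.4.2]dodeca-3,9-diene-2,8-dione
Product: 26 (1S)-1-[(5S,6S,11R,12R)-4,10,11,12-tetrabromo-9-[(1S)-1-hydroxybutyl]-2,8-dioxo-1,7-dioxadispiro[4.0.4.2]dodeca-3,9-dien-3-yl]butyl acetate
Conditions: Ac2O (1.0 equiv), Sc(OSO2CF3)3 (1 mol %), MeCN, −20 °C; recovered 25 is recycled
Reagents that add atoms: acetic anhydride, CC(=O)OC(C)=O
Why: Lewis-acid-catalysed acetylation with one equivalent of anhydride; the two hydroxyls are exchanged by the C2 axis, so the mono-acetate is a single compound. The amine-free conditions leave the vinylogous acyl bromides untouched.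

Step 17
Reactants: 26 (1S)-1-[(5S,6S,11R,12R)-4,10,11,12-tetrabromo-9-[(1S)-1-hydroxybutyl]-2,8-dioxo-1,7-dioxadispiro[4.0.4.2]dodeca-3,9-dien-3-yl]butyl acetate
Product: 27 (1S)-1-[(5S,6S,11R,12R)-9-[(1R)-1-(acetyloxy)butyl]-4,10,11,12-tetrabromo-2,8-dioxo-1,7-dioxadispiro[4.0.4.2]dodeca-3,9-dien-3-yl]butyl acetate
Conditions: PPh3, diisopropyl azodicarboxylate, CH3CO2H, toluene, −20 °C to 0 °C
Reagents that add atoms: acetic acid, CC(=O)O
Why: Mitsunobu esterification with SN2 inversion turns the remaining (S)-carbinol into the (R)-acetate and so gives the unlike pattern. The SN2′ position (C10) is tetrasubstituted, bears bromine and adjoins the spiro centre, which should favour direct displacement.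

Compound list
1 | methyl 2-oxohexanoate | CCCCC(=O)C(=O)OC | starting material
2 | carbon tetrabromide | BrC(Br)(Br)Br | starting material
3 | methyl 2-butyl-3,3-dibromoprop-2-enoate | CCCCC(C(=O)OC)=C(Br)Br | intermediate
4 | di-tert-butyl oxalate | CC(C)(C)OC(=O)C(=O)OC(C)(C)C | starting material
5 | butylmagnesium chloride | CCCC[Mg]Cl | starting material
6 | tert-butyl 2-oxohexanoate | CCCCC(=O)C(=O)OC(C)(C)C | intermediate
7 | tert-butyl 2-butyl-3,3-dibromoprop-2-enoate | CCCCC(C(=O)OC(C)(C)C)=C(Br)Br | intermediate
8 | 1,2-bis(trimethylsilyloxy)cyclobutene | C[Si](C)(C)OC1=C(O[Si](C)(C)C)CC1 | starting material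
9 | cyclobutane-1,2-dione | O=C1CCC1=O | intermediate
10 | 2,2-dimethoxycyclobutan-1-one | COC1(OC)CCC1=O | intermediate
11 | 4,4-dimethoxycyclobut-1-en-1-yl trifluoromethanesulfonate | COC1(OC)CC=C1OS(=O)(=O)C(F)(F)F | intermediate
12 | methyl (2E)-3-bromo-2-butyl-3-(chloromagnesio)prop-2-enoate, magnesium cis to the ester | CCCC/C(C(=O)OC)=C(\Br)[Mg]Cl | intermediate
13 | methyl (2E)-3-bromo-2-butyl-3-(chlorozincio)prop-2-enoate, zinc cis to the ester | CCCC/C(C(=O)OC)=C(\Br)[Zn]Cl | intermediate
14 | methyl (2E)-3-bromo-2-butyl-3-(4,4-dimethoxycyclobut-1-en-1-yl)prop-2-enoate | CCCC/C(C(=O)OC)=C(\Br)C1=CCC1(OC)OC | intermediate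
15 | (2E)-3-bromo-2-butyl-3-(4,4-dimethoxycyclobut-1-en-1-yl)prop-2-enoic acid | CCCC/C(C(=O)O)=C(\Br)C1=CCC1(OC)OC | intermediate
16 | (3S,4S)-3,8-dibromo-7-butyl-1,1-dimethoxy-5-oxaspiro[3.4]oct-7-en-6-one | CCCCC1=C(Br)[C@@]2(OC1=O)[C@@H](Br)CC2(OC)OC | intermediate
17 | (3S,4S)-3,8-dibromo-7-butyl-5-oxaspiro[3.4]oct-7-ene-1,6-dione | CCCCC1=C(Br)[C@@]2(OC1=O)[C@@H](Br)CC2=O | intermediate
18 | tert-butyl (2E)-3-bromo-2-butyl-3-(chloromagnesio)prop-2-enoate, magnesium cis to the ester | CCCC/C(C(=O)OC(C)(C)C)=C(\Br)[Mg]Cl | intermediate
19 | tert-butyl (2E)-3-bromo-2-butyl-3-[(3S,4S)-3,8-dibromo-7-butyl-1-hydroxy-6-oxo-5-oxaspiro[3.4]oct-7-en-1-yl]prop-2-enoate, both C1 epimers | CCCCC1=C(Br)[C@@]2(OC1=O)[C@@H](Br)CC2(O)/C(Br)=C(/CCCC)C(=O)OC(C)(C)C | intermediate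
20 | tert-butyl (2E)-3-bromo-2-butyl-3-[(3S,4S)-3,8-dibromo-7-butyl-6-oxo-5-oxaspiro[3.4]octa-1,7-dien-1-yl]prop-2-enoate | CCCCC1=C(Br)[C@@]2(OC1=O)[C@@H](Br)C=C2/C(Br)=C(/CCCC)C(=O)OC(C)(C)C | intermediate
21 | (2E)-3-bromo-2-butyl-3-[(3S,4S)-3,8-dibromo-7-butyl-6-oxo-5-oxaspiro[3.4]octa-1,7-dien-1-yl]prop-2-enoic acid | CCCCC1=C(Br)[C@@]2(OC1=O)[C@@H](Br)C=C2/C(Br)=C(/CCCC)C(=O)O | intermediate
22 | (5S,6S,11R,12R)-4,10,11,12-tetrabromo-3,9-dibutyl-1,7-dioxadispiro[4.0.4.2]dodeca-3,9-diene-2,8-dione | CCCCC1=C(Br)[C@@]2(OC1=O)[C@@H](Br)[C@H](Br)[C@@]21OC(=O)C(CCCC)=C1Br | intermediate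
23 | (5S,6S,11R,12R)-4,10,11,12-tetrabromo-3,9-bis[1-(tert-butylperoxy)butyl]-1,7-dioxadispiro[4.0.4.2]dodeca-3,9-diene-2,8-dione, chain centres unassigned | CCCC(OOC(C)(C)C)C1=C(Br)[C@@]2(OC1=O)[C@@H](Br)[C@H](Br)[C@@]21OC(=O)C(C(CCC)OOC(C)(C)C)=C1Br | intermediate
24 | (5S,6S,11R,12R)-4,10,11,12-tetrabromo-3,9-dibutanoyl-1,7-dioxadispiro[4.0.4.2]dodeca-3,9-diene-2,8-dione | CCCC(=O)C1=C(Br)[C@@]2(OC1=O)[C@@H](Br)[C@H](Br)[C@@]21OC(=O)C(C(=O)CCC)=C1Br | intermediate
25 | (5S,6S,11R,12R)-4,10,11,12-tetrabromo-3,9-bis[(1S)-1-hydroxybutyl]-1,7-dioxadispiro[4.0.4.2]dodeca-3,9-diene-2,8-dione | CCC[C@H](O)C1=C(Br)[C@@]2(OC1=O)[C@@H](Br)[C@H](Br)[C@@]21OC(=O)C([C@H](CCC)O)=C1Br | intermediate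
26 | (1S)-1-[(5S,6S,11R,12R)-4,10,11,12-tetrabromo-9-[(1S)-1-hydroxybutyl]-2,8-dioxo-1,7-dioxadispiro[4.0.4.2]dodeca-3,9-dien-3-yl]butyl acetate | CCC[C@H](OC(C)=O)C1=C(Br)[C@@]2(OC1=O)[C@@H](Br)[C@H](Br)[C@@]21OC(=O)C([C@H](CCC)O)=C1Br | intermediate
27 | (1S)-1-[(5S,6S,11R,12R)-9-[(1R)-1-(acetyloxy)butyl]-4,10,11,12-tetrabromo-2,8-dioxo-1,7-dioxadispiro[4.0.4.2]dodeca-3,9-dien-3-yl]butyl acetate | CCC[C@H](OC(C)=O)C1=C(Br)[C@@]2(OC1=O)[C@@H](Br)[C@H](Br)[C@@]21OC(=O)C([C@@H](CCC)OC(C)=O)=C1Br | target

Total step count: 17. Longest linear sequence: 14 steps (steps 4 to 17, from 8); steps 1 and 2 to 3 are side branches.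

Least certain steps

Step 14 (key step). The peroxyl radical is electrophilic and the allylic CH2 sits on an electron-poor alkene, so hydrogen abstraction may be slow. The oxidation may then stop at the mono-ketone or at the peroxide stage, or the hydroperoxide may begin to displace the C4/C10 bromides. Fallback, from 22 back to 24: Wohl–Ziegler bromination (N-bromosuccinimide, dibenzoyl peroxide, PhCF3, 80 °C) should give the bis(1-bromobutyl) compound F1. Silver-assisted hydrolysis (AgOSO2CF3, aqueous acetone) would give the mixture of chain-epimeric diols F2, and Dess–Martin periodinane (1,1,1-triacetoxy-1,1-dihydro-1,2-benziodoxol-3(1H)-one) would then give 24.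

Step 11. The carbenoid may act as a base on 17 (enolisation with loss of HBr to a cyclobutenone), may undergo α-elimination before it adds, or may add too slowly to a carbonyl flanked by a quaternary centre. Fallback, from 7 and 17 back to 19: the carbenoid from 7 is quenched with iodine to give tert-butyl (2Z)-3-bromo-2-butyl-3-iodoprop-2-enoate F3. F3 is then joined to 17 by Nozaki–Hiyama–Kishi coupling (CrCl2, NiCl2 cat., DMF/THF, rt). Zerovalent nickel inserts into the carbon–iodine bond in preference to the carbon–bromine bonds, and the alkenylchromium species is not basic.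

Step 9. The cyclobutene is electron-poor and hindered by the ketal, so bromonium transfer within the chiral ion pair may be slow and facial discrimination poor. Fallback, from 15 back to 16: uncatalysed bromolactonisation (N-bromosuccinimide, MeCN) to the racemate, then separation of the enantiomers by preparative chromatography on a chiral stationary phase; the enantiomer F4 is set aside.

Step 7. Zerovalent palladium may insert into the C–Br bond of the zinc reagent or of the product (oligomerisation), or the carbenoid may decompose before transmetalation. Fallback, from 3 and 11 back to 14: the carbenoid from 3 is quenched with iodine to give methyl (2Z)-3-bromo-2-butyl-3-iodoprop-2-enoate F5. Triflate 11 is borylated (bis(pinacolato)diboron, PdCl2(PPh3)2, PPh3, KOPh, toluene, 50 °C) to 2-(4,4-dimethoxycyclobut-1-en-1-yl)-4,4,5,5-tetramethyl-1,3,2-dioxaborolane F6. Suzuki coupling (Pd(PPh3)4, K3PO4, THF/H2O) then takes place at the carbon–iodine bond only.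

Step 13. Facial selectivity may be poor (Br+ entering syn to the C3 bromide, or closure to the cis-dioxy isomer), and SN2′ lactonisation with loss of bromide may compete. Fallback, from 21 back to 22: the closure is changed from substrate control to reagent control. Acid 21 is isolated and cyclised with N-bromosuccinimide under the chiral phthalazine catalyst of step 9, using the pseudoenantiomer whose preference reinforces that of the C3 bromide; no new compound is formed (F0).

Step 17. The Morita–Baylis–Hillman-type carbinol may react by SN2′ or elimination, and PPh3 may add to C4/C10 with loss of bromide. Fallback, from 26 back to 27: Dess–Martin oxidation to the keto acetate F7, reduction with the (S)-enantiomer of the oxazaborolidine of step 15 and catecholborane to the (1R)-hydroxy acetate F8, and acetylation as in step 16.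

Further compounds
F1 | step 14 | (5S,6S,11R,12R)-4,10,11,12-tetrabromo-3,9-bis(1-bromobutyl)-1,7-dioxadispiro[4.0.4.2]dodeca-3,9-diene-2,8-dione, chain centres unassigned | CCCC(Br)C1=C(Br)[C@@]2(OC1=O)[C@@H](Br)[C@H](Br)[C@@]21OC(=O)C(C(Br)CCC)=C1Br
F2 | step 14 | (5S,6S,11R,12R)-4,10,11,12-tetrabromo-3,9-bis(1-hydroxybutyl)-1,7-dioxadispiro[4.0.4.2]dodeca-3,9-diene-2,8-dione, mixture of chain epimers | CCCC(O)C1=C(Br)[C@@]2(OC1=O)[C@@H](Br)[C@H](Br)[C@@]21OC(=O)C(C(CCC)O)=C1Br
F3 | step 11 | tert-butyl (2Z)-3-bromo-2-butyl-3-iodoprop-2-enoate | CCCC/C(C(=O)OC(C)(C)C)=C(\Br)I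
F4 | step 9 | (3R,4R)-3,8-dibromo-7-butyl-1,1-dimethoxy-5-oxaspiro[3.4]oct-7-en-6-one | CCCCC1=C(Br)[C@]2(OC1=O)[C@H](Br)CC2(OC)OC
F5 | step 7 | methyl (2Z)-3-bromo-2-butyl-3-iodoprop-2-enoate | CCCC/C(C(=O)OC)=C(\Br)I
F6 | step 7 | 2-(4,4-dimethoxycyclobut-1-en-1-yl)-4,4,5,5-tetramethyl-1,3,2-dioxaborolane | COC1(OC)CC=C1B1OC(C)(C)C(C)(C)O1
F0 | step 13 | none | none
F7 | step 17 | (1S)-1-[(5S,6S,11R,12R)-4,10,11,12-tetrabromo-9-butanoyl-2,8-dioxo-1,7-dioxadispiro[4.0.4.2]dodeca-3,9-dien-3-yl]butyl acetate | CCC[C@H](OC(C)=O)C1=C(Br)[C@@]2(OC1=O)[C@@H](Br)[C@H](Br)[C@@]21OC(=O)C(C(=O)CCC)=C1Br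
F8 | step 17 | (1S)-1-[(5S,6S,11R,12R)-4,10,11,12-tetrabromo-9-[(1R)-1-hydroxybutyl]-2,8-dioxo-1,7-dioxadispiro[4.0.4.2]dodeca-3,9-dien-3-yl]butyl acetate | CCC[C@H](OC(C)=O)C1=C(Br)[C@@]2(OC1=O)[C@@H](Br)[C@H](Br)[C@@]21OC(=O)C([C@@H](CCC)O)=C1Br
A1 | alternative 1 | dispiro bis(4-hydroxybutenolide) with (S)- and (R)-1-(tert-butyldimethylsilyloxy)butyl chains on the trans-dibromocyclobutane core | CCC[C@H](O[Si](C)(C)C(C)(C)C)C1=C(O)[C@@]2(OC1=O)[C@@H](Br)[C@H](Br)[C@@]21OC(=O)C([C@@H](CCC)O[Si](C)(C)C(C)(C)C)=C1O
A2 | alternative 2 | trans-3,4-dibromocyclobutane-1,2-diylidene bis(allenoate) with (S)- and (R)-1-acetoxybutyl groups, allene axes not encoded | CCC[C@H](OC(C)=O)C(C(=O)OC)=C=C1[C@@H](Br)[C@H](Br)C1=C=C(C(=O)OC)[C@@H](CCC)OC(C)=O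
A3 | alternative 3 | (5S,6S,11R,12R)-4,10,11,12-tetrabromo-3-[(1S)-1-hydroxybutyl]-9-[(1R)-1-hydroxybutyl]-1,7-dioxadispiro[4.0.4.2]dodeca-3,9-diene-2,8-dione | CCC[C@H](O)C1=C(Br)[C@@]2(OC1=O)[C@@H](Br)[C@H](Br)[C@@]21OC(=O)C([C@@H](CCC)O)=C1Br
A4 | alternative 3 | (5S,6S,11R,12R)-4,10,11,12-tetrabromo-3,9-bis[(1R)-1-hydroxybutyl]-1,7-dioxadispiro[4.0.4.2]dodeca-3,9-diene-2,8-dione | CCC[C@@H](O)C1=C(Br)[C@@]2(OC1=O)[C@@H](Br)[C@H](Br)[C@@]21OC(=O)C([C@@H](CCC)O)=C1Br
A5 | alternative 3 | butanal | CCCC=O
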